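## Retrosynthetic overview

1. The target comes from its bis-silyl ether by fluoride, and that from a 1,4-dimethoxyarene by oxidative demethylation. No ring is built: the only ring is carried from 4-methoxy-2-methylphenol and turned into the quinone at the end.
2. C14′=C15′ comes from a Wittig reaction; C10′=C11′ (E) and C12′–C13′ come from a Johnson–Claisen rearrangement of an isopropenyl carbinol made from a C10′ aldehyde.
3. C8′–C9′ and both stereocentres come from an intermolecular Evans syn-glycolate aldol between a (silyloxy)acetyl oxazolidinone (C9′–C10′) and an aryl-bearing (2E,6E)-enal (C1′–C8′).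
4. The enal comes from SeO2 oxidation of the terminal E-methyl of a geranyl arene, itself made by CuI-catalysed coupling of an aryl Grignard reagent with geranyl bromide.

Assumption: side-chain carbons are numbered C1′ (ring CH2) to C15′; the carbinol centre made in step 12 is carried as an epimer mixture (left open in its SMILES) because step 13 destroys it.

Abbreviations: TBS = tert-butyldimethylsilyl; Ar = 2,5-dimethoxy-3-methylphenyl.

## Route

Step 1
Reactants: 1 4-methoxy-2-methylphenol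
Product: 2 2-bromo-4-methoxy-6-methylphenol
Conditions: Br2 (1.0 equiv), CH2Cl2, 0 °C
Reagents that add atoms: bromine, BrBr
Why: Electrophilic aromatic bromination goes to the only free position ortho to the strongly directing OH, since the para position is blocked by OMe.

Step 2
Reactants: 2 2-bromo-4-methoxy-6-methylphenol
Product: 3 1-bromo-2,5-dimethoxy-3-methylbenzene
Conditions: MeI, K2CO3, acetone, reflux
Reagents that add atoms: iodomethane, CI
Why: Williamson O-methylation of the phenoxide gives the hydroquinone dimethyl ether that masks the quinone.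

Step 3
Reactants: 3 1-bromo-2,5-dimethoxy-3-methylbenzene; 4 geranyl bromide, (2E)-1-bromo-3,7-dimethylocta-2,6-diene
Product: 6 1-[(2E)-3,7-dimethylocta-2,6-dien-1-yl]-2,5-dimethoxy-3-methylbenzene, via arylmagnesium bromide 5 (not isolated)
Conditions: Mg, THF, reflux; then CuI (10 mol %), 4, THF, 0 °C to rt
Reagents that add atoms: none
Why: Grignard formation followed by CuI-catalysed SN2 allylic substitution on the primary allylic bromide joins aryl and geranyl carbons with retention of the E olefin.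

Step 4
Reactants: 6 1-[(2E)-3,7-dimethylocta-2,6-dien-1-yl]-2,5-dimethoxy-3-methylbenzene
Product: 7 (2E,6E)-8-(2,5-dimethoxy-3-methylphenyl)-2,6-dimethylocta-2,6-dien-1-ol
Conditions: SeO2 (0.2 equiv), t-BuOOH (3 equiv), salicylic acid (0.1 equiv), CH2Cl2, 0 °C to rt
Reagents that add atoms: selenium dioxide (catalytic oxygen carrier), O=[Se]=O; tert-butyl hydroperoxide (terminal oxygen source), CC(C)(C)OO
Why: Catalytic SeO2 allylic oxidation (ene reaction then [2,3]-sigmatropic shift) attacks the E-methyl of the terminal, most accessible trisubstituted olefin and gives the E allylic alcohol; any enal 8 formed alongside is carried into step 5.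

Step 5
Reactants: 7 (2E,6E)-8-(2,5-dimethoxy-3-methylphenyl)-2,6-dimethylocta-2,6-dien-1-ol
Product: 8 (2E,6E)-8-(2,5-dimethoxy-3-methylphenyl)-2,6-dimethylocta-2,6-dienal
Conditions: MnO2 (activated, excess), CH2Cl2, rt
Reagents that add atoms: none
Why: MnO2 oxidises only the allylic alcohol, without E/Z isomerisation and without touching the arene or the other olefin.

Step 6
Reactants: 9 glycolic acid
Product: 10 tert-butyldimethylsilyl 2-[(tert-butyldimethylsilyl)oxy]acetate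
Conditions: TBSCl (2.2 equiv), imidazole, DMF, rt
Reagents that add atoms: tert-butyldimethylsilyl chloride, CC(C)(C)[Si](C)(C)Cl
Why: Imidazole-promoted silylation caps both the hydroxyl and the carboxyl group.

Step 7
Reactants: 10 tert-butyldimethylsilyl 2-[(tert-butyldimethylsilyl)oxy]acetate; 11 (4S)-4-benzyl-1,3-oxazolidin-2-one
Product: 14 (4S)-4-benzyl-3-{2-[(tert-butyldimethylsilyl)oxy]acetyl}-1,3-oxazolidin-2-one, via silyloxyacetyl chloride 12 (not isolated), via lithium oxazolidinide 13 (not isolated)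
Conditions: 10, (COCl)2, DMF (cat.), CH2Cl2, 0 °C to rt, concentrate; 11, n-BuLi, THF, −78 °C; combine, −78 to 0 °C
Reagents that add atoms: none
Why: Oxalyl chloride converts the silyl ester directly into the acid chloride under neutral conditions that spare the silyl ether, and N-acylation of the lithiated auxiliary gives the glycolate imide.

Step 8
Reactants: 14 (4S)-4-benzyl-3-{2-[(tert-butyldimethylsilyl)oxy]acetyl}-1,3-oxazolidin-2-one; 8 (2E,6E)-8-(2,5-dimethoxy-3-methylphenyl)-2,6-dimethylocta-2,6-dienal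
Product: 17 (4S)-4-benzyl-3-[(2S,3R,4E,8E)-2-(TBS-oxy)-10-Ar-3-hydroxy-4,8-dimethyldeca-4,8-dienoyl]-1,3-oxazolidin-2-one, via boron Z-enolate 15 (not isolated), via boron aldolate 16 (not isolated)
Conditions: Bu2BOTf (1.2 equiv), Et3N (1.4 equiv), CH2Cl2, −78 to 0 °C; 8, −78 to 0 °C; pH 7 buffer, MeOH, 30% H2O2, 0 °C
Reagents that add atoms: none
Why: Evans syn-aldol: the Z boron enolate reacts through a Zimmerman–Traxler chair on the face away from the benzyl group of the (S)-auxiliary, forming C8′–C9′ and setting the 2S,3R pair (C9′ and C8′, both R in the target) as the syn diol.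

Step 9
Reactants: 17 the aldol adduct
Product: 18 (2S,3R,4E,8E)-2-(TBS-oxy)-10-Ar-3-hydroxy-N-methoxy-N,4,8-trimethyldeca-4,8-dienamide
Conditions: MeNH(OMe)·HCl, Me3Al, CH2Cl2, −20 to 0 °C; aq. KNaC4H4O6
Reagents that add atoms: N,O-dimethylhydroxylamine hydrochloride, CNOC.Cl
Why: Weinreb transamination by the aluminium amide, assisted by the free β-hydroxyl, cleaves the auxiliary at the exocyclic carbonyl without retro-aldol or epimerisation.

Step 10
Reactants: 18 the Weinreb amide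
Product: 19 (2S,3R,4E,8E)-2,3-bis(TBS-oxy)-10-Ar-N-methoxy-N,4,8-trimethyldeca-4,8-dienamide
Conditions: TBSOTf, 2,6-lutidine, CH2Cl2, −78 to 0 °C
Reagents that add atoms: tert-butyldimethylsilyl trifluoromethanesulfonate, CC(C)(C)[Si](C)(C)OS(=O)(=O)C(F)(F)F
Why: Silylation of the hindered secondary allylic alcohol with the silyl triflate protects the second diol oxygen with the same fluoride-labile group.

Step 11
Reactants: 19 the bis-silylated Weinreb amide
Product: 20 (2S,3R,4E,8E)-2,3-bis(TBS-oxy)-10-Ar-4,8-dimethyldeca-4,8-dienal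
Conditions: i-Bu2AlH, THF, −78 °C; aq. KNaC4H4O6
Reagents that add atoms: none
Why: Hydride reduction of a Weinreb amide stops at the chelated tetrahedral aluminium intermediate and releases the aldehyde only on work-up, so there is no over-reduction or α-epimerisation.

Step 12
Reactants: 20 the bis-silyloxy aldehyde
Product: 21 (3RS,4R,5R,6E,10E)-4,5-bis(TBS-oxy)-12-Ar-2,6,10-trimethyldodeca-1,6,10-trien-3-ol
Conditions: CH2=C(CH3)MgBr, THF, −78 °C; aq. NH4Cl at −78 °C
Reagents that add atoms: isopropenylmagnesium bromide, CC(=C)[Mg]Br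
Why: Grignard 1,2-addition to the aldehyde is fast at −78 °C, and the cold quench prevents silyl migration; the configuration of the new carbinol is irrelevant.

Step 13
Reactants: 21 the isopropenyl carbinol
Product: 23 ethyl (4E,6R,7R,8E,12E)-6,7-bis(TBS-oxy)-14-Ar-4,8,12-trimethyltetradeca-4,8,12-trienoate, via ketene acetal 22 (not isolated)
Conditions: MeC(OEt)3 (excess), EtCO2H (cat.), 135–140 °C, EtOH distilled off
Reagents that add atoms: triethyl orthoacetate, CCOC(C)(OCC)OCC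
Why: Johnson–Claisen [3,3]-sigmatropic rearrangement through a chair with the bulky bis-silyloxy substituent equatorial gives the E trisubstituted C10′=C11′ olefin from both carbinol epimers and adds C13′–C14′.

Step 14
Reactants: 23 the ethyl ester
Product: 24 (4E,6R,7R,8E,12E)-6,7-bis(TBS-oxy)-14-Ar-4,8,12-trimethyltetradeca-4,8,12-trienal
Conditions: i-Bu2AlH (1.05 equiv), CH2Cl2, −78 °C; aq. KNaC4H4O6
Reagents that add atoms: none
Why: Partial ester reduction works because the aluminium hemiacetal is stable at −78 °C and collapses to the aldehyde only on work-up.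

Step 15
Reactants: 24 the trienal
Product: 25 1-[(2E,6E,8R,9R,10E)-8,9-bis(TBS-oxy)-3,7,11,15-tetramethylhexadeca-2,6,10,14-tetraen-1-yl]-2,5-dimethoxy-3-methylbenzene
Conditions: i-PrPPh3I, n-BuLi, THF, 0 °C; then 24, −78 °C to rt
Reagents that add atoms: isopropyltriphenylphosphonium iodide, CC(C)[P+](c1ccccc1)(c1ccccc1)c1ccccc1.[I-]
Why: Wittig olefination with the non-stabilised isopropylidene ylide installs the terminal trisubstituted olefin, which has no geometry to control.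

Step 16
Reactants: 25 the bis-silylated dimethoxyarene
Product: 26 2-[(2E,6E,8R,9R,10E)-8,9-bis(TBS-oxy)-3,7,11,15-tetramethylhexadeca-2,6,10,14-tetraen-1-yl]-6-methylcyclohexa-2,5-diene-1,4-dione
Conditions: (NH4)2Ce(NO3)6 (2.5 equiv), MeCN/THF/H2O, 0 °C, 20 min
Reagents that add atoms: water, O
Why: Oxidative demethylation of the 1,4-dimethoxyarene by tetravalent cerium gives the p-quinone much faster than the trisubstituted olefins or secondary silyl ethers react, and the silyl groups keep the glycol from oxidative cleavage.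

Step 17
Reactants: 26 the bis-silylated quinone
Product: 27 2-[(2E,6E,8R,9R,10E)-8,9-dihydroxy-3,7,11,15-tetramethylhexadeca-2,6,10,14-tetraen-1-yl]-6-methylcyclohexa-2,5-diene-1,4-dione
Conditions: HF·pyridine, pyridine, THF, 0 °C to rt
Reagents that add atoms: none
Why: Buffered fluoride desilylation frees both allylic hydroxyls without the acid or base that would ionise the bis-allylic diol or cyclise the prenyl quinone.

## Compound list

1 | 4-methoxy-2-methylphenol | COc1ccc(O)c(C)c1 | starting material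
2 | 2-bromo-4-methoxy-6-methylphenol | COc1cc(C)c(O)c(Br)c1 | intermediate
3 | 1-bromo-2,5-dimethoxy-3-methylbenzene | COc1cc(C)c(OC)c(Br)c1 | intermediate
4 | geranyl bromide, (2E)-1-bromo-3,7-dimethylocta-2,6-diene | CC(C)=CCC/C(C)=C/CBr | starting material
5 | (2,5-dimethoxy-3-methylphenyl)magnesium bromide | COc1cc(C)c(OC)c([Mg]Br)c1 | intermediate (not isolated)
6 | 1-[(2E)-3,7-dimethylocta-2,6-dien-1-yl]-2,5-dimethoxy-3-methylbenzene | CC(C)=CCC/C(C)=C/Cc1cc(OC)cc(C)c1OC | intermediate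
7 | (2E,6E)-8-(2,5-dimethoxy-3-methylphenyl)-2,6-dimethylocta-2,6-dien-1-ol | OC/C(C)=C/CC/C(C)=C/Cc1cc(OC)cc(C)c1OC | intermediate
8 | (2E,6E)-8-(2,5-dimethoxy-3-methylphenyl)-2,6-dimethylocta-2,6-dienal | O=C/C(C)=C/CC/C(C)=C/Cc1cc(OC)cc(C)c1OC | intermediate
9 | glycolic acid | OCC(=O)O | starting material
10 | tert-butyldimethylsilyl 2-[(tert-butyldimethylsilyl)oxy]acetate | CC(C)(C)[Si](C)(C)OCC(=O)O[Si](C)(C)C(C)(C)C | intermediate
11 | (4S)-4-benzyl-1,3-oxazolidin-2-one | O=C1N[C@@H](Cc2ccccc2)CO1 | starting material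
12 | 2-[(tert-butyldimethylsilyl)oxy]acetyl chloride | CC(C)(C)[Si](C)(C)OCC(=O)Cl | intermediate (not isolated)
13 | lithium (4S)-4-benzyl-2-oxo-1,3-oxazolidin-3-ide | [Li]N1[C@@H](Cc2ccccc2)COC1=O | intermediate (not isolated)
14 | (4S)-4-benzyl-3-{2-[(tert-butyldimethylsilyl)oxy]acetyl}-1,3-oxazolidin-2-one | CC(C)(C)[Si](C)(C)OCC(=O)N1[C@@H](Cc2ccccc2)COC1=O | intermediate
15 | (Z)-dibutylboron enolate of 14 | CCCCB(CCCC)O/C(=C\O[Si](C)(C)C(C)(C)C)N1[C@@H](Cc2ccccc2)COC1=O | intermediate (not isolated)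
16 | O-dibutylboryl aldolate of 17 | O=C([C@@H](O[Si](C)(C)C(C)(C)C)[C@H](OB(CCCC)CCCC)/C(C)=C/CC/C(C)=C/Cc1cc(OC)cc(C)c1OC)N1[C@@H](Cc2ccccc2)COC1=O | intermediate (not isolated)
17 | (4S)-4-benzyl-3-[(2S,3R,4E,8E)-2-(TBS-oxy)-10-(2,5-dimethoxy-3-methylphenyl)-3-hydroxy-4,8-dimethyldeca-4,8-dienoyl]-1,3-oxazolidin-2-one | O=C([C@@H](O[Si](C)(C)C(C)(C)C)[C@H](O)/C(C)=C/CC/C(C)=C/Cc1cc(OC)cc(C)c1OC)N1[C@@H](Cc2ccccc2)COC1=O | intermediate
18 | (2S,3R,4E,8E)-2-(TBS-oxy)-10-(2,5-dimethoxy-3-methylphenyl)-3-hydroxy-N-methoxy-N,4,8-trimethyldeca-4,8-dienamide | CON(C)C(=O)[C@@H](O[Si](C)(C)C(C)(C)C)[C@H](O)/C(C)=C/CC/C(C)=C/Cc1cc(OC)cc(C)c1OC | intermediate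
19 | (2S,3R,4E,8E)-2,3-bis(TBS-oxy)-10-(2,5-dimethoxy-3-methylphenyl)-N-methoxy-N,4,8-trimethyldeca-4,8-dienamide | CON(C)C(=O)[C@@H](O[Si](C)(C)C(C)(C)C)[C@H](O[Si](C)(C)C(C)(C)C)/C(C)=C/CC/C(C)=C/Cc1cc(OC)cc(C)c1OC | intermediate
20 | (2S,3R,4E,8E)-2,3-bis(TBS-oxy)-10-(2,5-dimethoxy-3-methylphenyl)-4,8-dimethyldeca-4,8-dienal | O=C[C@@H](O[Si](C)(C)C(C)(C)C)[C@H](O[Si](C)(C)C(C)(C)C)/C(C)=C/CC/C(C)=C/Cc1cc(OC)cc(C)c1OC | intermediate
21 | (3RS,4R,5R,6E,10E)-4,5-bis(TBS-oxy)-12-(2,5-dimethoxy-3-methylphenyl)-2,6,10-trimethyldodeca-1,6,10-trien-3-ol (C3 epimer mixture) | C=C(C)C(O)[C@@H](O[Si](C)(C)C(C)(C)C)[C@H](O[Si](C)(C)C(C)(C)C)/C(C)=C/CC/C(C)=C/Cc1cc(OC)cc(C)c1OC | intermediate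
22 | mixed ketene acetal, the 3-O-(1-ethoxyethenyl) ether of 21 | CCOC(=C)OC(C(C)=C)[C@@H](O[Si](C)(C)C(C)(C)C)[C@H](O[Si](C)(C)C(C)(C)C)/C(C)=C/CC/C(C)=C/Cc1cc(OC)cc(C)c1OC | intermediate (not isolated)
23 | ethyl (4E,6R,7R,8E,12E)-6,7-bis(TBS-oxy)-14-(2,5-dimethoxy-3-methylphenyl)-4,8,12-trimethyltetradeca-4,8,12-trienoate | CCOC(=O)CC/C(C)=C/[C@@H](O[Si](C)(C)C(C)(C)C)[C@H](O[Si](C)(C)C(C)(C)C)/C(C)=C/CC/C(C)=C/Cc1cc(OC)cc(C)c1OC | intermediate
24 | (4E,6R,7R,8E,12E)-6,7-bis(TBS-oxy)-14-(2,5-dimethoxy-3-methylphenyl)-4,8,12-trimethyltetradeca-4,8,12-trienal | O=CCC/C(C)=C/[C@@H](O[Si](C)(C)C(C)(C)C)[C@H](O[Si](C)(C)C(C)(C)C)/C(C)=C/CC/C(C)=C/Cc1cc(OC)cc(C)c1OC | intermediate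
25 | 1-[(2E,6E,8R,9R,10E)-8,9-bis(TBS-oxy)-3,7,11,15-tetramethylhexadeca-2,6,10,14-tetraen-1-yl]-2,5-dimethoxy-3-methylbenzene | CC(C)=CCC/C(C)=C/[C@@H](O[Si](C)(C)C(C)(C)C)[C@H](O[Si](C)(C)C(C)(C)C)/C(C)=C/CC/C(C)=C/Cc1cc(OC)cc(C)c1OC | intermediate
26 | 2-[(2E,6E,8R,9R,10E)-8,9-bis(TBS-oxy)-3,7,11,15-tetramethylhexadeca-2,6,10,14-tetraen-1-yl]-6-methylcyclohexa-2,5-diene-1,4-dione | CC(C)=CCC/C(C)=C/[C@@H](O[Si](C)(C)C(C)(C)C)[C@H](O[Si](C)(C)C(C)(C)C)/C(C)=C/CC/C(C)=C/CC1=CC(=O)C=C(C)C1=O | intermediate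
27 | 2-[(2E,6E,8R,9R,10E)-8,9-dihydroxy-3,7,11,15-tetramethylhexadeca-2,6,10,14-tetraen-1-yl]-6-methylcyclohexa-2,5-diene-1,4-dione | CC(C)=CCC/C(C)=C/[C@@H](O)[C@H](O)/C(C)=C/CC/C(C)=C/CC1=CC(=O)C=C(C)C1=O | target

## Step count and risks

Total steps: 17. Longest linear sequence: 15 steps (1 → 2 → 3 → 6 → 7 → 8 → 17 → 18 → 19 → 20 → 21 → 23 → 24 → 25 → 26 → 27); the glycolate branch (9 → 10 → 14) adds 2 steps.

The three steps most likely to fail:

**Step 4 (SeO2 oxidation of 6).** The electron-rich arene and the benzylic–allylic CH2 can compete with the terminal methyl, so yield and site selectivity may be poor. The fallback oxidises before the arene is attached. It sets out from 3 (used as its Grignard reagent 5) and comes back to the route at 7. Commercial geranyl acetate F1 is oxidised with SeO2 (cat.)/t-BuOOH, where the acetate deactivates the near olefin, to (2E,6E)-8-hydroxy-3,7-dimethylocta-2,6-dien-1-yl acetate F2. Silylation (TBSCl, imidazole) gives (2E,6E)-8-(TBS-oxy)-3,7-dimethylocta-2,6-dien-1-yl acetate F3, and methanolysis (K2CO3, MeOH) gives (2E,6E)-8-(TBS-oxy)-3,7-dimethylocta-2,6-dien-1-ol F4. Mesylation and bromide exchange (MsCl, Et3N; LiBr, THF) give (2E,6E)-1-bromo-8-(TBS-oxy)-3,7-dimethylocta-2,6-diene F5. CuI-catalysed coupling with 5 gives the TBS ether of 7 F6, and Bu4NF in THF releases 7.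

**Step 13 (Johnson–Claisen at 140 °C on a hindered substrate with acid-sensitive allylic silyl ethers).** The fallback builds the same olefin by olefination and allyl–allyl coupling instead of a sigmatropic shift. It sets out from 20 and comes back to the route at 25. Aldehyde 20 reacts with the stabilised ylide ethyl 2-(triphenylphosphoranylidene)propanoate (CH2Cl2, rt) to give ethyl (2E,4R,5R,6E,10E)-4,5-bis(TBS-oxy)-12-Ar-2,6,10-trimethyldodeca-2,6,10-trienoate F7. i-Bu2AlH reduction gives the allylic alcohol (2E,4R,5R,6E,10E)-4,5-bis(TBS-oxy)-12-Ar-2,6,10-trimethyldodeca-2,6,10-trien-1-ol F8. MsCl/Et3N then LiBr gives the corresponding allylic bromide F9. Alkylation of lithiated 3-methylbut-2-enyl phenyl sulfone (n-BuLi, THF, −78 °C) with F9 gives the C13′ phenylsulfonyl derivative of 25 F10 as an epimer mixture. Reductive desulfonylation (Na(Hg), Na2HPO4, MeOH/THF, −20 °C) gives 25.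

**Step 16 (oxidation with (NH4)2Ce(NO3)6).** The acidic oxidant may strip a silyl ether and then cleave the glycol, or attack the polyene. The fallback replaces the chemical oxidant by an electrochemical two-stage unmasking. It sets out from 25 and comes back to the route at 26. Anodic oxidation of 25 (Pt anode, 1% KOH in MeOH, 0 °C, constant current) gives the quinone bis(dimethyl ketal) 1-[(2E,6E,8R,9R,10E)-8,9-bis(TBS-oxy)-3,7,11,15-tetramethylhexadeca-2,6,10,14-tetraen-1-yl]-3,3,6,6-tetramethoxy-5-methylcyclohexa-1,4-diene F11. Brief hydrolysis (dilute aq. AcOH, acetone, 0 °C to rt) gives 26.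

## Further compounds

F1 | step 4 | geranyl acetate, (2E)-3,7-dimethylocta-2,6-dien-1-yl acetate | CC(C)=CCC/C(C)=C/COC(C)=O
F2 | step 4 | (2E,6E)-8-hydroxy-3,7-dimethylocta-2,6-dien-1-yl acetate | OC/C(C)=C/CC/C(C)=C/COC(C)=O
F3 | step 4 | (2E,6E)-8-(TBS-oxy)-3,7-dimethylocta-2,6-dien-1-yl acetate | CC(C)(C)[Si](C)(C)OC/C(C)=C/CC/C(C)=C/COC(C)=O
F4 | step 4 | (2E,6E)-8-(TBS-oxy)-3,7-dimethylocta-2,6-dien-1-ol | CC(C)(C)[Si](C)(C)OC/C(C)=C/CC/C(C)=C/CO
F5 | step 4 | (2E,6E)-1-bromo-8-(TBS-oxy)-3,7-dimethylocta-2,6-diene | CC(C)(C)[Si](C)(C)OC/C(C)=C/CC/C(C)=C/CBr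
F6 | step 4 | TBS ether of 7, tert-butyl{[(2E,6E)-8-(2,5-dimethoxy-3-methylphenyl)-2,6-dimethylocta-2,6-dien-1-yl]oxy}dimethylsilane | CC(C)(C)[Si](C)(C)OC/C(C)=C/CC/C(C)=C/Cc1cc(OC)cc(C)c1OC
F7 | step 13 | ethyl (2E,4R,5R,6E,10E)-4,5-bis(TBS-oxy)-12-(2,5-dimethoxy-3-methylphenyl)-2,6,10-trimethyldodeca-2,6,10-trienoate | CCOC(=O)/C(C)=C/[C@@H](O[Si](C)(C)C(C)(C)C)[C@H](O[Si](C)(C)C(C)(C)C)/C(C)=C/CC/C(C)=C/Cc1cc(OC)cc(C)c1OC
F8 | step 13 | (2E,4R,5R,6E,10E)-4,5-bis(TBS-oxy)-12-(2,5-dimethoxy-3-methylphenyl)-2,6,10-trimethyldodeca-2,6,10-trien-1-ol | OC/C(C)=C/[C@@H](O[Si](C)(C)C(C)(C)C)[C@H](O[Si](C)(C)C(C)(C)C)/C(C)=C/CC/C(C)=C/Cc1cc(OC)cc(C)c1OC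
F9 | step 13 | (2E,4R,5R,6E,10E)-1-bromo-4,5-bis(TBS-oxy)-12-(2,5-dimethoxy-3-methylphenyl)-2,6,10-trimethyldodeca-2,6,10-triene | BrC/C(C)=C/[C@@H](O[Si](C)(C)C(C)(C)C)[C@H](O[Si](C)(C)C(C)(C)C)/C(C)=C/CC/C(C)=C/Cc1cc(OC)cc(C)c1OC
F10 | step 13 | C13′ phenylsulfonyl derivative of 25 (epimer mixture at the sulfone carbon) | CC(C)=CC(C/C(C)=C/[C@@H](O[Si](C)(C)C(C)(C)C)[C@H](O[Si](C)(C)C(C)(C)C)/C(C)=C/CC/C(C)=C/Cc1cc(OC)cc(C)c1OC)S(=O)(=O)c1ccccc1
F11 | step 16 | 1-[(2E,6E,8R,9R,10E)-8,9-bis(TBS-oxy)-3,7,11,15-tetramethylhexadeca-2,6,10,14-tetraen-1-yl]-3,3,6,6-tetramethoxy-5-methylcyclohexa-1,4-diene | CC(C)=CCC/C(C)=C/[C@@H](O[Si](C)(C)C(C)(C)C)[C@H](O[Si](C)(C)C(C)(C)C)/C(C)=C/CC/C(C)=C/CC1=CC(OC)(OC)C=C(C)C1(OC)OC
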